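**Minutes: cedar against elm**

A small charge of free catalyst, 26 µM, stands in both cedar and elm, and the meeting asked which flask holds more target after 5.0 min.

| flask | substrate | other conformer | free catalyst | temperature | remark | time |
|---|---|---|---|---|---|---|
| west | 0.013 M | 1.3 mM | 13 µM | 46 °C | run made earlier |  |
| north-east | 0.013 M | 1.3 mM | 52 µM | 60 °C | run made earlier |  |
| south-west | 0.019 M | 1.3 mM | 26 µM | 46 °C | run made earlier |  |
| cedar | 0.013 M | 1.30 mM | 26 µM | 65 °C |  | 5.0 min |
| elm | 0.013 M | 1.30 mM | 26 µM | 40 °C |  | 5.0 min |

- west (time / min: target / %): 1.33: 3; 4.00: 5; 8.00: 15; 10.0: 11; 15.0: 16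
- north-east (time / min: target / %): 0.500: 4; 0.833: 11; 1.50: 13; 3.00: 25; 6.00: 36
- south-west (time / min: target / %): 1.33: 2; 4.00: 10; 8.00: 21; 10.0: 25; 15.0: 29

(standard deviation of a reading: 2 percentage points)

* the flask with the highest amount of target, in percent of the substrate and other conformer together charged ("all alike" if they lie within 1.5 percentage points) (cedar / elm / all alike)
* final target, as a percentage of the substrate and other conformer together charged, in cedar
* final target, as a percentage of the substrate and other conformer together charged, in elm

- in a conversion other conformer counts as not yet reacted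

The first speaker took y as target in fraction of the charge, and L as minus the logarithm of one minus y. She noted that at 15.0 min the south-west run had twice the free catalyst of the west run and twice its L, despite different substrate. She therefore proposed the catalyst dose D, charged free catalyst times time, and κ, which is L per unit dose. This is a pseudo-first-order constant per unit of catalyst.

The second speaker objected that κ from the last south-west reading comes out lower. South-west gives 1110 L mol⁻¹ min⁻¹ at 10.0 min, but 878 L mol⁻¹ min⁻¹ at 15.0 min. The meeting kept the earlier reading, and north-east at 3.00 min, which gives 1840 L mol⁻¹ min⁻¹. Each carries the scatter of 2 percentage points.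

I drew an apparent activation energy of 32.3 kJ mol⁻¹ through these two readings. That puts κ at 2190 L mol⁻¹ min⁻¹ for cedar, and this κ, L per unit dose, is carried on. For elm it puts κ at 877 L mol⁻¹ min⁻¹.

Both flasks have a dose of 130 µM·min. My first answer for cedar is κD, 28.5%. Substrate falls meanwhile, so I multiplied κD by one minus y over 2 and went round again. That gave 24.4%, then 25.0%. The same rounds for elm gave 10.8%.

The forecast gave 19% for cedar, below mine, and 10% for elm: “Cedar still wins at 5 min.”

Cedar gives 23.9% against my 25.0%, and elm gives 10.8% against my 10.8%. Cedar still holds 71.6% of the catalyst charged as free catalyst at 5.00 min.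

    2 free catalyst → spent catalyst (k = 6.90 L mol⁻¹ s⁻¹, Ea = 46.0 kJ mol⁻¹)
    substrate + free catalyst → free catalyst + target (k = 18.0 L mol⁻¹ s⁻¹, Ea = 40.0 kJ mol⁻¹)
    substrate ⇌ other conformer (K = 0.160, k = 0.00210 s⁻¹, Ea = 83.0 kJ mol⁻¹, ΔH = 9.00 kJ mol⁻¹)
    free catalyst + other conformer → free catalyst + isomer of the product (k = 60.0 L mol⁻¹ s⁻¹, Ea = 43.0 kJ mol⁻¹)
    (constants at 40 °C)

A neighbour of cedar has 16.0 µM of free catalyst, so its dose is 80.0 µM·min. There κD is 17.5%, the second round gives 16.1%, and that flask holds 17.0% of target.

The earlier runs and the new flask come from a simulation from invented constants.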